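The runs were generated by integration from invented constants; the scatter is artificial.

- Suppose each substrate lost takes one reagent with it. Then [reagent] − [substrate] is an invariant, 0.0300 M in the zeta run, and you can read [reagent] off any substrate reading.

all flasks: substrate 0.10 M
- zeta: reagent 0.13 M; scavenger 0.30 M; run made earlier
- south: reagent 0.130 M; scavenger 0.150 M; time 30 min
- south-east: reagent 0.130 M; scavenger 0.200 M; time 30 min

zeta run (percent of the substrate charged)

| time / min | substrate / % | target / % |
|---|---|---|
| 5.00 | 81 | 8 |
| 10.0 | 70 | 17 |
| 15.0 | 64 | 25 |
| 20.0 | 51 | 38 |
| 25.0 | 45 | 43 |
| 30.0 | 44 | 52 |

(readings scatter by 2 percentage points)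

- part of the substrate that has reacted at the end, south
- part of the substrate that has reacted at the end, south-east
- what raising the concentration of scavenger from its lowest to its highest value here does to the part of the substrate that has reacted (changes below 5 percentage points count as none) (it falls / it rises / no change)

- the analysis behind the earlier runs scatters by 2 percentage points, standard deviation
- no earlier run changes the charge of scavenger; that part of a forecast is a guess

- The bench rule for a reagent in excess is pseudo-first-order decay, with k[reagent] held constant. The zeta run was charged at [reagent]/[substrate] = 1.30, and at its last reading the invariant gives [reagent] = 0.0740 M, which is 56.9% of its charge, so the rule is past its border.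
- Now integrate rate = k[substrate][reagent] with the invariant. The last zeta reading gives 0.286 L mol⁻¹ min⁻¹, the zeta constant: the loss rate of substrate divided by [substrate][reagent], a reading with that reading's scatter.
- Compare two moments in the zeta run: k[reagent] drifts from 0.0372 min⁻¹ at the start to 0.0212 min⁻¹ at the last reading. Frozen at the start, it would put 67.2% reacted, but the reading says 56.0%.
- South and south-east share zeta's substrate and reagent charges and its time. No earlier run varies the scavenger, so I guess 56.0% for both, above the forecast.
- The forecast says 54% (41% to 68%) for south and 55% (44% to 66%) for south-east, with trend no change, since “halving it should matter little”.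
- The flask gives 58.0% in south and 58.0% in south-east, a change of 0.083 percentage points, so the trend is no change.

    substrate + reagent → intermediate + released group (k = 0.310 L mol⁻¹ min⁻¹)
    intermediate → target (k = 0.150 min⁻¹)
    reagent + released group ⇌ idle adduct, settled at all times (K = 13.0 L mol⁻¹)
    scavenger + released group → scavenged by-product (k = 20.0 L mol⁻¹ min⁻¹)

- In south, as charged, the scavenger step alone gives released group a half-life of 0.23 min, far shorter than the 17 min of substrate by its first step alone. In south-east, substrate's half-life by that step stands at 31 min at 30.0 min, with 71% of the scavenger left. For south at 15.0 min, the zeta constant puts substrate at 62.7%, and the flask holds 61.0%. For the same south-east flask read later, at 50 min, it gives 30.1%, and the flask holds 28.2%.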